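**Strategy.** The cyclohexane ring (C6 with the hydroxypropyl arm, C7 with the enal, C8, C9, carbinol C10, quaternary C11) is disconnected at C6–C11 and C7–C8. One copper-bis(oxazoline)-catalysed Diels–Alder reaction of a chelating α'-hydroxy enone (C6=C7) with 4-methyl-5-vinyl-2,3-dihydrofuran (C8=C9–C10=C11) forms both bonds and sets C6 and C11. It exploits the oxygen on C10 beside quaternary C11: tying O–C10 and C11–C12–C13 into a dihydrofuran fixes the enol ether geometry, masks the C10 ketone and leaves C13–O as the handle for the side chain, which is joined by Negishi coupling. The hydroxy ketone later becomes the methyl ketone and then the enal.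

Key step: step 5

Remark on locants: C1 is the aldehyde carbon, C2 its α-carbon (methyl C25), C3 the primary carbinol carbon, C6–C11 the ring, C12–C24 the side chain with its carbinol at C21. Compounds 2, 16 and 21 are taken as catalogue chemicals.

Step 1
Reactants: 1 3-hydroxy-3-methylbutan-2-one; 2 4-[(tert-butyldimethylsilyl)oxy]butanal
Product: 4 8-[(tert-butyldimethylsilyl)oxy]-2,5-dihydroxy-2-methyloctan-3-one (racemic at its C5), via dilithium dianion 3 (not isolated)
Conditions: LiN(iPr)2 (2.1 equiv), THF, −78 °C; then 2, −78 °C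
Reagents that add atoms: none
Why: Aldol addition of the alkoxide enolate of 1 (its methyl group is the only enolisable position) to aldehyde 2; the new carbinol centre is removed in step 2 and needs no control.

Step 2
Reactants: 4 8-[(tert-butyldimethylsilyl)oxy]-2,5-dihydroxy-2-methyloctan-3-one
Product: 6 (E)-8-[(tert-butyldimethylsilyl)oxy]-2-hydroxy-2-methyloct-4-en-3-one, via secondary mesylate 5 (not isolated)
Conditions: MeSO2Cl (1.2 equiv), Et3N (3 equiv), CH2Cl2, 0 to 23 °C
Reagents that add atoms: none
Why: Mesylation of the secondary alcohol followed by E1cB elimination through the ketone enolate should give the conjugated (E)-enone, the tertiary alcohol being too hindered to react.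

Step 3
Reactants: 7 3-methyloxolan-2-one (α-methyl-γ-butyrolactone, racemic)
Product: 9 4-methyl-2,3-dihydrofuran-5-yl diphenyl phosphate, via potassium enolate 8 (not isolated)
Conditions: KN(SiMe3)2, (PhO)2P(O)Cl present from the start, THF/DMPU, −78 °C
Reagents that add atoms: diphenyl chlorophosphate, O=P(Cl)(Oc1ccccc1)Oc1ccccc1
Why: O-Phosphorylation of the lactone enolate with in situ trapping (ketene acetal phosphate formation) should outrun Claisen self-condensation and puts a cross-coupling handle on the carbon that becomes C10.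

Step 4
Reactants: 9 4-methyl-2,3-dihydrofuran-5-yl diphenyl phosphate; 10 tributyl(vinyl)stannane
Product: 11 5-ethenyl-4-methyl-2,3-dihydrofuran
Conditions: Pd(PPh3)4 (5 mol%), LiCl (3 equiv), THF, 65 °C
Reagents that add atoms: none
Why: Stille coupling of a lactone-derived ketene acetal phosphate with a vinylstannane is an established entry to 2-alkoxy dienes, and the ring holds the methyl group cis to the vinyl group.

Step 5
Reactants: 6 (E)-8-[(tert-butyldimethylsilyl)oxy]-2-hydroxy-2-methyloct-4-en-3-one; 11 5-ethenyl-4-methyl-2,3-dihydrofuran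
Product: 12 1-[(3aR,4S,5R)-4-{3-[(tert-butyldimethylsilyl)oxy]propyl}-3a-methyl-2,3,3a,4,5,6-hexahydro-1-benzofuran-5-yl]-2-hydroxy-2-methylpropan-1-one (6S,7R,11R)
Conditions: Cu(OTf)2 (10 mol%), 2,2'-(propane-2,2-diyl)bis[(4S)-4-tert-butyl-4,5-dihydro-1,3-oxazole] (11 mol%), 4 Å molecular sieves, CH2Cl2, −20 to 23 °C, 11 in excess
Reagents that add atoms: none
Why: The hydroxy ketone of 6 binds the copper-bis(oxazoline) complex as a five-membered chelate with the enone s-cis, and the electron-rich 2-alkoxy diene 11 should add in a concerted but strongly asynchronous [4+2] cycloaddition in which the C6–C11 bond leads and the C7–C8 bond follows in the same event. The closest known reaction type is the copper-bis(oxazoline)-catalysed Diels–Alder reaction of chelating α'-hydroxy enones, together with Lewis-acid Diels–Alder reactions of 2-oxy dienes that build quaternary centres. The ring C6–C7–C8–C9–C10–C11 closes by the [4+2] cycloaddition itself; should the event turn stepwise, the second bond is a 6-endo-trig Michael closure of the copper enolate at C7 onto C8 of the unsaturated oxocarbenium ion. C6 is set by the ligand, whose tert-butyl group screens the C6-Re/C7-Si face of the planar chelate so that the diene adds to the C6-Si/C7-Re face; C11 is set by the endo transition state and the ring-fixed enol ether geometry (methyl inside, C12 outside), which places the C11 methyl cis to the C6 chain; C7 (acyl endo, cis to C12) is erased later. The step needs para regiochemistry and ring closure at carbon: the donor oxygen on C10 makes C11 the nucleophilic terminus and C6 is the β-carbon of the activated enone, while an oxygen-closed hetero-adduct would be an allyl vinyl ketal that can still reach 12 by [3,3] shift.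

Step 6
Reactants: 12 hexahydrobenzofuran adduct (6S,7R,11R)
Product: 13 1-[(1R,2S,3R)-2-{3-[(tert-butyldimethylsilyl)oxy]propyl}-3-(2-hydroxyethyl)-3-methyl-4-oxocyclohexyl]-2-hydroxy-2-methylpropan-1-one
Conditions: pyridinium p-toluenesulfonate (0.1 equiv), acetone/H2O (10:1), 23 °C
Reagents that add atoms: water, O
Why: Acid-catalysed enol ether hydrolysis (protonation at C9, hydration of the oxocarbenium ion, opening of the hemiketal) should unveil the C10 ketone and the C13 alcohol while the primary silyl ether survives.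

Step 7
Reactants: 13 keto alcohol (6S,7R,11R)
Product: 14 1-[(1R,2S,3R)-2-{3-[(tert-butyldimethylsilyl)oxy]propyl}-3-(2-iodoethyl)-3-methyl-4-oxocyclohexyl]-2-hydroxy-2-methylpropan-1-one
Conditions: I2, PPh3, imidazole, CH2Cl2, 0 °C
Reagents that add atoms: iodine, [I][I]
Why: The Appel reaction converts only the primary C13 alcohol into the iodide under near-neutral conditions, leaving the tertiary alcohol and both ketones untouched.

Step 8
Reactants: 15 3-methylbut-2-enal; 16 allenylboronic acid pinacol ester
Product: 17 (R)-6-methylhept-5-en-1-yn-4-ol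
Conditions: (R)-3,3'-bis(2,4,6-triisopropylphenyl)-1,1'-binaphthyl-2,2'-diyl hydrogen phosphate (5 mol%), 4 Å molecular sieves, toluene, −20 °C
Reagents that add atoms: none
Why: Chiral phosphoric acid-catalysed propargylation of an aldehyde by an allenylboronate through a closed six-membered transition state; by analogy with the allylboration model the (R)-acid should direct addition to the Re face and set the future C21 as (R).

Step 9
Reactants: 17 (R)-6-methylhept-5-en-1-yn-4-ol
Product: 18 (R)-tert-butyldimethyl[(6-methylhept-5-en-1-yn-4-yl)oxy]silane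
Conditions: tBuMe2SiCl, imidazole, DMF, 23 °C
Reagents that add atoms: tert-butyldimethylsilyl chloride, C[Si](C)(Cl)C(C)(C)C
Why: Silyl ether formation protects the C21 alcohol for the organometallic steps without touching the stereocentre.

Step 10
Reactants: 18 (R)-silyl ether of 17
Product: 20 (1E,4R)-4-[(tert-butyldimethylsilyl)oxy]-1-iodo-2,6-dimethylhepta-1,5-diene, via alkenylalane 19 (not isolated)
Conditions: Me3Al (2 equiv), Cp2ZrCl2 (25 mol%), CH2Cl2, 0 to 23 °C; then I2, THF, −30 °C
Reagents that add atoms: trimethylaluminium, C[Al](C)C; iodine, [I][I]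
Why: Negishi carboalumination adds methyl and aluminium syn across the terminal alkyne with methyl on the internal carbon, and iodinolysis with retention should give the (E)-alkenyl iodide that fixes the C18=C19 geometry.

Step 11
Reactants: 21 4-(trimethylsilyl)but-3-yn-1-ol
Product: 22 (4-iodobut-1-yn-1-yl)trimethylsilane
Conditions: I2, PPh3, imidazole, CH2Cl2, 0 °C
Reagents that add atoms: iodine, [I][I]
Why: Appel reaction of a primary alcohol gives the iodide needed for zinc insertion.

Step 12
Reactants: 20 (1E,4R)-alkenyl iodide; 22 (4-iodobut-1-yn-1-yl)trimethylsilane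
Product: 24 (5E,8R)-8-[(tert-butyldimethylsilyl)oxy]-6,10-dimethyl-1-(trimethylsilyl)undeca-5,9-dien-1-yne, via alkylzinc iodide 23 (not isolated)
Conditions: 22, Zn dust, LiCl, THF, 40 °C; then 20, Pd(PPh3)4 (3 mol%), THF, 23 °C
Reagents that add atoms: none
Why: Negishi coupling of a homopropargylic zinc iodide with an alkenyl iodide forms the C17–C18 bond with retention of the (E) geometry.

Step 13
Reactants: 24 silylated enyne
Product: 25 (5E,8R)-8-[(tert-butyldimethylsilyl)oxy]-6,10-dimethylundeca-5,9-dien-1-yne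
Conditions: K2CO3 (cat.), MeOH, 23 °C
Reagents that add atoms: none
Why: Methanolysis of the alkynylsilane frees the terminal alkyne, and the silyl ether on oxygen is stable to carbonate in methanol.

Step 14
Reactants: 25 terminal alkyne
Product: 27 (1E,5E,8R)-8-[(tert-butyldimethylsilyl)oxy]-1-iodo-2,6,10-trimethylundeca-1,5,9-triene, via alkenylalane 26 (not isolated)
Conditions: Me3Al (2 equiv), Cp2ZrCl2 (25 mol%), CH2Cl2, 0 to 23 °C; then I2, THF, −30 °C
Reagents that add atoms: trimethylaluminium, C[Al](C)C; iodine, [I][I]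
Why: A second Negishi carboalumination with iodinolysis should set the (E)-C14=C15 alkene and place the coupling handle on C14.

Step 15
Reactants: 14 iodo ketone (6S,7R,11R); 27 (1E,5E,8R)-alkenyl iodide
Product: 29 1-[(1R,2S,3R)-2-{3-[(tert-butyldimethylsilyl)oxy]propyl}-3-[(3E,7E,10R)-10-[(tert-butyldimethylsilyl)oxy]-4,8,12-trimethyltrideca-3,7,11-trien-1-yl]-3-methyl-4-oxocyclohexyl]-2-hydroxy-2-methylpropan-1-one, via alkylzinc iodide 28 (not isolated)
Conditions: 14, Zn dust, LiCl, THF, 40 °C; then 27, Pd(dppf)Cl2 (5 mol%), THF/NMP, 23 °C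
Reagents that add atoms: none
Why: Negishi coupling: zinc insertion into the primary iodide tolerates the ketones and the hindered tertiary alcohol, and palladium-catalysed coupling with 27 forms the C13–C14 bond with retention of the (E) geometry.

Step 16
Reactants: 29 coupled hydroxy diketone (6S,7R,11R,21R)
Product: 30 triol (6S,7R,10R,11R,21R) with the tertiary alcohol at C10 and a 2,3-dihydroxy-3-methylbutan-2-yl group on C7 (C2 epimers)
Conditions: MeMgBr (6 equiv), CeCl3, THF, −78 to 0 °C
Reagents that add atoms: methylmagnesium bromide, C[Mg]Br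
Why: Grignard addition (organocerium variant) to both ketones at once: the ring should sit in the chair with the C6 and C7 substituents equatorial and the C11 methyl axial, so methyl enters C10 axially from the face opposite the C11 methyl and the C6 chain and leaves the new hydroxyl cis to the C11 methyl (10R), while the diol formed at C2 masks the methyl ketone.

Step 17
Reactants: 30 triol
Product: 31 methyl ketone: 1-[(1R,2S,3R,4R)-…-4-hydroxy-3,4-dimethylcyclohexyl]ethan-1-one carrying the C6 and C11 chains of 29 (6S,7R,10R,11R,21R)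
Conditions: NaIO4, THF/H2O (pH 7 buffer), 23 °C
Reagents that add atoms: none
Why: Periodate glycol cleavage acts only on the vicinal ditertiary diol, releasing acetone and the C2 methyl ketone.

Step 18
Reactants: 31 methyl ketone
Product: 33 enol triflate with the C7=C2 alkene, triflyloxy group cis to C6 and methyl cis to C8 (6S,10R,11R,21R), via dilithium alkoxide enolate 32 (not isolated)
Conditions: LiN(SiMe3)2 (1.95 equiv), THF, −78 to 23 °C, 2 h; then PhNTf2 (1.1 equiv), 0 °C
Reagents that add atoms: N-phenylbis(trifluoromethanesulfonimide), O=S(=O)(N(c1ccccc1)S(=O)(=O)C(F)(F)F)C(F)(F)F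
Why: Thermodynamic enolate formation and O-triflation: reversible deprotonation should favour the more substituted C7=C2 enolate with its oxygen cis to the more crowded C6 and its methyl cis to C8 (allylic strain), and the hindered tertiary alkoxide should not compete for the triflating agent.

Step 19
Reactants: 33 enol triflate
Product: 34 bis(tert-butyldimethylsilyl) ether of the target at O3 and O21 (6S,10R,11R,21R)
Conditions: Pd(PPh3)4 (10 mol%), CO (3 atm), Bu3SnH (slow addition), THF, 50 °C
Reagents that add atoms: carbon monoxide, [C-]#[O+]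
Why: Palladium-catalysed reductive carbonylation (formylation) of an alkenyl triflate replaces the triflate by CHO with retention of alkene geometry, so the aldehyde ends cis to C6.

Step 20
Reactants: 34 bis-silyl enal
Product: 35 CNP0270422.1 (6S,10R,11R,21R)
Conditions: Bu4NF (3 equiv), AcOH (3 equiv), THF, 0 to 23 °C
Reagents that add atoms: none
Why: Fluoride-mediated cleavage of both silyl ethers; buffering with acetic acid should prevent γ-deprotonation of the enal, which would threaten C6 and the alkene geometry.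

**Compound list**

1 | 3-hydroxy-3-methylbutan-2-one | CC(=O)C(C)(C)O | starting material
2 | 4-[(tert-butyldimethylsilyl)oxy]butanal | O=CCCCO[Si](C)(C)C(C)(C)C | starting material
3 | dilithium dianion of 1 | [Li]OC(C)(C)C(=C)O[Li] | intermediate
4 | 8-[(tert-butyldimethylsilyl)oxy]-2,5-dihydroxy-2-methyloctan-3-one (racemic) | CC(C)(O)C(=O)CC(O)CCCO[Si](C)(C)C(C)(C)C | intermediate
5 | 5-O-mesylate of 4 | CC(C)(O)C(=O)CC(OS(C)(=O)=O)CCCO[Si](C)(C)C(C)(C)C | intermediate
6 | (E)-8-[(tert-butyldimethylsilyl)oxy]-2-hydroxy-2-methyloct-4-en-3-one | CC(C)(O)C(=O)/C=C/CCCO[Si](C)(C)C(C)(C)C | intermediate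
7 | 3-methyloxolan-2-one (racemic) | CC1CCOC1=O | starting material
8 | potassium enolate of 7 | CC1=C(O[K])OCC1 | intermediate
9 | 4-methyl-2,3-dihydrofuran-5-yl diphenyl phosphate | CC1=C(OP(=O)(Oc2ccccc2)Oc2ccccc2)OCC1 | intermediate
10 | tributyl(vinyl)stannane | C=C[Sn](CCCC)(CCCC)CCCC | starting material
11 | 5-ethenyl-4-methyl-2,3-dihydrofuran | C=CC1=C(C)CCO1 | intermediate
12 | Diels–Alder adduct (3aR,4S,5R; locants 6S,7R,11R) | C1C[C@]2(C)[C@@H](CCCO[Si](C)(C)C(C)(C)C)[C@H](C(=O)C(C)(C)O)CC=C2O1 | intermediate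
13 | keto alcohol (6S,7R,11R) | OCC[C@]1(C)[C@@H](CCCO[Si](C)(C)C(C)(C)C)[C@H](C(=O)C(C)(C)O)CCC1=O | intermediate
14 | iodo ketone (6S,7R,11R) | ICC[C@]1(C)[C@@H](CCCO[Si](C)(C)C(C)(C)C)[C@H](C(=O)C(C)(C)O)CCC1=O | intermediate
15 | 3-methylbut-2-enal | CC(C)=CC=O | starting material
16 | allenylboronic acid pinacol ester | C=C=CB1OC(C)(C)C(C)(C)O1 | starting material
17 | (R)-6-methylhept-5-en-1-yn-4-ol | CC(C)=C[C@H](O)CC#C | intermediate
18 | (R)-tert-butyldimethylsilyl ether of 17 | CC(C)=C[C@H](O[Si](C)(C)C(C)(C)C)CC#C | intermediate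
19 | (E)-alkenyl(dimethyl)alane from 18 | CC(C)=C[C@H](O[Si](C)(C)C(C)(C)C)C/C(C)=C/[Al](C)C | intermediate
20 | (1E,4R)-4-[(tert-butyldimethylsilyl)oxy]-1-iodo-2,6-dimethylhepta-1,5-diene | CC(C)=C[C@H](O[Si](C)(C)C(C)(C)C)C/C(C)=C/I | intermediate
21 | 4-(trimethylsilyl)but-3-yn-1-ol | C[Si](C)(C)C#CCCO | starting material
22 | (4-iodobut-1-yn-1-yl)trimethylsilane | C[Si](C)(C)C#CCCI | intermediate
23 | [4-(trimethylsilyl)but-3-yn-1-yl]zinc iodide | C[Si](C)(C)C#CCC[Zn]I | intermediate
24 | (5E,8R)-8-[(tert-butyldimethylsilyl)oxy]-6,10-dimethyl-1-(trimethylsilyl)undeca-5,9-dien-1-yne | CC(C)=C[C@H](O[Si](C)(C)C(C)(C)C)C/C(C)=C/CCC#C[Si](C)(C)C | intermediate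
25 | (5E,8R)-8-[(tert-butyldimethylsilyl)oxy]-6,10-dimethylundeca-5,9-dien-1-yne | CC(C)=C[C@H](O[Si](C)(C)C(C)(C)C)C/C(C)=C/CCC#C | intermediate
26 | (1E,5E)-alkenyl(dimethyl)alane from 25 | CC(C)=C[C@H](O[Si](C)(C)C(C)(C)C)C/C(C)=C/CC/C(C)=C/[Al](C)C | intermediate
27 | (1E,5E,8R)-8-[(tert-butyldimethylsilyl)oxy]-1-iodo-2,6,10-trimethylundeca-1,5,9-triene | CC(C)=C[C@H](O[Si](C)(C)C(C)(C)C)C/C(C)=C/CC/C(C)=C/I | intermediate
28 | alkylzinc iodide from 14 | I[Zn]CC[C@]1(C)[C@@H](CCCO[Si](C)(C)C(C)(C)C)[C@H](C(=O)C(C)(C)O)CCC1=O | intermediate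
29 | coupled hydroxy diketone (6S,7R,11R,21R) | CC(C)=C[C@H](O[Si](C)(C)C(C)(C)C)C/C(C)=C/CC/C(C)=C/CC[C@]1(C)[C@@H](CCCO[Si](C)(C)C(C)(C)C)[C@H](C(=O)C(C)(C)O)CCC1=O | intermediate
30 | triol (6S,7R,10R,11R,21R; C2 epimers) | CC(C)=C[C@H](O[Si](C)(C)C(C)(C)C)C/C(C)=C/CC/C(C)=C/CC[C@]1(C)[C@@H](CCCO[Si](C)(C)C(C)(C)C)[C@H](C(C)(O)C(C)(C)O)CC[C@@]1(C)O | intermediate
31 | methyl ketone (6S,7R,10R,11R,21R) | CC(C)=C[C@H](O[Si](C)(C)C(C)(C)C)C/C(C)=C/CC/C(C)=C/CC[C@]1(C)[C@@H](CCCO[Si](C)(C)C(C)(C)C)[C@H](C(C)=O)CC[C@@]1(C)O | intermediate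
32 | dilithium alkoxide enolate of 31 | CC(C)=C[C@H](O[Si](C)(C)C(C)(C)C)C/C(C)=C/CC/C(C)=C/CC[C@]1(C)[C@@H](CCCO[Si](C)(C)C(C)(C)C)/C(=C(/C)O[Li])CC[C@@]1(C)O[Li] | intermediate
33 | enol triflate (6S,10R,11R,21R) | CC(C)=C[C@H](O[Si](C)(C)C(C)(C)C)C/C(C)=C/CC/C(C)=C/CC[C@]1(C)[C@@H](CCCO[Si](C)(C)C(C)(C)C)/C(=C(/C)OS(=O)(=O)C(F)(F)F)CC[C@@]1(C)O | intermediate
34 | 3,21-bis-O-(tert-butyldimethylsilyl) enal | CC(C)=C[C@H](O[Si](C)(C)C(C)(C)C)C/C(C)=C/CC/C(C)=C/CC[C@]1(C)[C@@H](CCCO[Si](C)(C)C(C)(C)C)/C(=C(/C)C=O)CC[C@@]1(C)O | intermediate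
35 | CNP0270422.1 (6S,10R,11R,21R) | CC(C)=C[C@H](O)C/C(C)=C/CC/C(C)=C/CC[C@]1(C)[C@@H](CCCO)/C(=C(/C)C=O)CC[C@@]1(C)O | target

**Totals.** Total step count: 20. Longest linear sequence: 12 steps (steps 8, 9, 10, 12, 13, 14, 15, 16, 17, 18, 19, 20, from 3-methylbut-2-enal).

**Steps most likely to fail**

Step 5. The fully substituted C11 terminus may add only slowly, ring closure may occur at oxygen instead of carbon, and endo control may erode with the inside methyl group. The fallback sets out from 6 and 11 and divides the union into two known operations. A copper-bis(oxazoline)-catalysed inverse-demand hetero-Diels–Alder reaction, with 6 as the oxadiene and the C10=C11 enol ether of 11 as the 2π partner, gives the cis-fused 2-[7a-ethenyl-3a-methyl-4-(3-silyloxypropyl)-3,3a,4,7a-tetrahydro-2H-furo[2,3-b]pyran-6-yl]propan-2-ol F1 (C6–C11 bond). Heating F1 in toluene at 110 °C then triggers the Claisen [3,3] rearrangement of its allyl vinyl ether unit (C8=C9–C10–O–C2=C7), which forms C7–C8 and comes back to the route at 12.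

Step 18. Enolate equilibration may favour the methyl-derived enolate or give both alkene geometries, and the tertiary alkoxide may consume triflating agent. The fallback sets out from 31. Silylation under equilibrating conditions (Me3SiCl, NaI, Et3N, MeCN) gives the bis(trimethylsilyl) compound F2, which carries the C10 silyl ether and the tetrasubstituted silyl enol ether and can be purified. MeLi then releases the lithium enolate F3 regiospecifically, PhNTf2 converts it into the C10-silylated enol triflate F4, and K2CO3 in MeOH removes the tertiary silyl group to come back to the route at 33.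

Step 19. Oxidative addition into the hindered tetrasubstituted triflate may be slow, and hydride transfer to the alkenylpalladium species may outrun CO insertion. The fallback sets out from 33. A Stille coupling with (tributylstannyl)methanol (Pd(PPh3)4, LiCl, dioxane, 90 °C) gives the allylic alcohol F5, and MnO2 in CH2Cl2 oxidises only this primary allylic alcohol to come back to the route at 34.

Further compounds
F1 | step 5 | hetero-Diels–Alder ketal, cis-fused furo[2,3-b]pyran | C=C[C@@]12OCC[C@]1(C)[C@@H](CCCO[Si](C)(C)C(C)(C)C)C=C(C(C)(C)O)O2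
F2 | step 18 | 10-O-trimethylsilyl silyl enol ether of 31 | CC(C)=C[C@H](O[Si](C)(C)C(C)(C)C)C/C(C)=C/CC/C(C)=C/CC[C@]1(C)[C@@H](CCCO[Si](C)(C)C(C)(C)C)/C(=C(/C)O[Si](C)(C)C)CC[C@@]1(C)O[Si](C)(C)C
F3 | step 18 | lithium enolate with the C10 trimethylsilyl ether | CC(C)=C[C@H](O[Si](C)(C)C(C)(C)C)C/C(C)=C/CC/C(C)=C/CC[C@]1(C)[C@@H](CCCO[Si](C)(C)C(C)(C)C)/C(=C(/C)O[Li])CC[C@@]1(C)O[Si](C)(C)C
F4 | step 18 | 10-O-trimethylsilyl ether of 33 | CC(C)=C[C@H](O[Si](C)(C)C(C)(C)C)C/C(C)=C/CC/C(C)=C/CC[C@]1(C)[C@@H](CCCO[Si](C)(C)C(C)(C)C)/C(=C(/C)OS(=O)(=O)C(F)(F)F)CC[C@@]1(C)O[Si](C)(C)C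
F5 | step 19 | allylic alcohol (C1 as CH2OH) | CC(C)=C[C@H](O[Si](C)(C)C(C)(C)C)C/C(C)=C/CC/C(C)=C/CC[C@]1(C)[C@@H](CCCO[Si](C)(C)C(C)(C)C)/C(=C(/C)CO)CC[C@@]1(C)O
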